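**Strategy.** Ring C is a 5-pentylresorcinol ring of polyketide type with the ether oxygen on C1', hydroxyls on C2' and C4', and the pentyl chain on C6'. The route cuts its C1'–C6' bond, which unfolds the ring into an undecane-2,4,6-trione whose C1 is already bonded to the ring A oxygen. One base-mediated aldol condensation and aromatisation re-forms C1'–C6', closes ring C with both hydroxyls free, and so delivers the crowded diaryl ether without any aryl–oxygen coupling. The precursor is a ring A N,N-diethyl toluamide (4-OMe, 6-CH3) carrying OCH2–CO–CH2–CO–CH2–CO–C5H11 at C2. Its amide shields the ring A carbonyl in base and later directs lateral lithiation of the 6-methyl group to build lactone ring B.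

Key step: step 6

Remark: ring A is the benzene ring of the isocoumarin, ring B its lactone ring and ring C the pentylresorcinol ring (primed locants); the triketone chain is numbered from the OCH2 carbon (C1) to the pentyl terminus (C11). The target is achiral. The stereocentres of the transient compounds 11 and 17 disappear within their own steps, and the 2,6-disubstituted diethylamides are carried as racemic rotamers.

Step 1
Reactants: 1 methyl orsellinate (methyl 2,4-dihydroxy-6-methylbenzoate)
Product: 2 methyl 2-hydroxy-4-methoxy-6-methylbenzoate
Conditions: MeI (1.1 equiv), K2CO3 (1.1 equiv), acetone, 50 °C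
Reagents that add atoms: iodomethane, CI
Why: Williamson O-methylation; the 2-OH is held in a hydrogen bond to the ester carbonyl and is less acidic, so one equivalent of MeI should alkylate only the free 4-OH.

Step 2
Reactants: 2 methyl 2-hydroxy-4-methoxy-6-methylbenzoate
Product: 3 2-hydroxy-4-methoxy-6-methylbenzoic acid
Conditions: KOH (5 equiv), EtOH/H2O, reflux; then 2 M HCl, 0 °C
Reagents that add atoms: potassium hydroxide, [K+].[OH-]
Why: Ester saponification by acyl–oxygen cleavage, which should proceed at reflux even on this 2,6-disubstituted salicylate; the phenoxide–carboxylate dianion does not decarboxylate, and the free acid is only liberated in the cold.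

Step 3
Reactants: 3 2-hydroxy-4-methoxy-6-methylbenzoic acid
Product: 5 N,N-diethyl-2-hydroxy-4-methoxy-6-methylbenzamide, via acid chloride 4 (not isolated)
Conditions: SOCl2 (3 equiv), DMF (1 mol%), toluene, 50 °C, evaporate; then Et2NH (4 equiv), CH2Cl2, 0 °C→rt
Reagents that add atoms: diethylamine, CCNCC
Why: Acyl chloride formation followed by Schotten–Baumann-type aminolysis, the standard way to force a di-ortho-substituted benzoic acid onto a secondary amine; excess Et2NH should also cleave any O-acylated by-product back to the phenol.

Step 4
Reactants: 5 N,N-diethyl-2-hydroxy-4-methoxy-6-methylbenzamide; 6 methyl bromoacetate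
Product: 7 methyl 2-[2-(diethylcarbamoyl)-5-methoxy-3-methylphenoxy]acetate
Conditions: 6 (1.2 equiv), K2CO3 (2 equiv), DMF, 50 °C
Reagents that add atoms: none
Why: Williamson ether synthesis; the phenoxide displaces bromide from an unhindered primary α-bromo ester by SN2, so the future diaryl ether oxygen is alkylated at a CH2 without steric difficulty.

Step 5
Reactants: 7 methyl 2-[2-(diethylcarbamoyl)-5-methoxy-3-methylphenoxy]acetate; 8 nonane-2,4-dione
Product: 10 N,N-diethyl-4-methoxy-6-methyl-2-[(2,4,6-trioxoundecyl)oxy]benzamide, via dilithium dienolate 9 (not isolated)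
Conditions: 8 (3.0 equiv), LiN(i-Pr)2 (5.9 equiv), THF, −78→0 °C; then 7 (1 equiv), −78→0 °C; aq. NH4Cl, 1 M HCl to pH 5
Reagents that add atoms: none
Why: Claisen-type C-acylation of a β-diketone 1,3-dianion; the second deprotonation of 8 should occur at the unsubstituted C1 methyl, this terminal carbon is the most nucleophilic site and adds to the activated α-aryloxy ester, the excess dianion serves as base for the more acidic triketone, and no free amide base remains to touch the toluamide methyl group.

Step 6
Reactants: 10 N,N-diethyl-4-methoxy-6-methyl-2-[(2,4,6-trioxoundecyl)oxy]benzamide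
Product: 12 N,N-diethyl-2-(2,4-dihydroxy-6-pentylphenoxy)-4-methoxy-6-methylbenzamide, via cyclic aldol carbinol 11 (not isolated)
Conditions: KOH (1 M aq., 6 equiv), THF, degassed, 0 °C→rt; then 1 M HCl to pH 3
Reagents that add atoms: none
Why: Hydroxide deprotonates the triketone reversibly, and because the aryloxy oxygen acidifies C1–H and C3–H the negative charge gathers in the C1–C4 half (C1=C2/C3=C4 dienolate) while C6 stays ketonic, so C1 adds to C6 in an intramolecular aldol reaction to give carbinol 11, which loses water by E1cB elimination and tautomerises to the aromatic bis-phenoxide that is protonated on work-up. The closest known reaction is the base-mediated cyclisation of acyclic 2,4,6-triketones to 5-substituted resorcinols, the laboratory counterpart of polyketide aromatisation. Ring C closes in a 6-(enolendo)-exo-trig mode, because both enolate carbons (C1 and C2) end up inside the new ring and the C6 carbonyl oxygen outside it, a stereoelectronically favoured closure. No stereocentre remains, since the two centres of 11 are erased on aromatisation. The selectivity needed is closure from C1 onto C6 instead of from C7 onto C2 (which would give a 4-butyl-5-(aryloxymethyl)resorcinol), and it is secured by the inductive effect of the aryloxy group, which makes C1–H clearly more acidic than the alkyl-substituted C7–H and keeps C2 enolised and therefore non-electrophilic. Attack of the C1 enolate on the ring A carbonyl (benzofuranone formation) and saponification are prevented by the hindered, twisted tertiary amide, and cold, oxygen-free conditions limit retro-Claisen cleavage and phenoxide oxidation.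

Step 7
Reactants: 12 N,N-diethyl-2-(2,4-dihydroxy-6-pentylphenoxy)-4-methoxy-6-methylbenzamide
Product: 13 N,N-diethyl-2-(2,4-dimethoxy-6-pentylphenoxy)-4-methoxy-6-methylbenzamide
Conditions: MeI (3 equiv), K2CO3 (4 equiv), acetone, reflux
Reagents that add atoms: iodomethane, CI
Why: Williamson O-methylation of both phenols, which removes the acidic OH groups before the amide-base step and puts all three oxygens under the same protecting group for a single final deprotection.

Step 8
Reactants: 14 hexanoyl chloride
Product: 15 N-methoxy-N-methylhexanamide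
Conditions: MeNHOMe·HCl (1.1 equiv), Et3N (2.2 equiv), CH2Cl2, 0 °C→rt
Reagents that add atoms: N,O-dimethylhydroxylamine hydrochloride, CNOC.Cl
Why: N-Acylation of an amine by an acid chloride (Weinreb amide formation), a routine Schotten–Baumann-type reaction.

Step 9
Reactants: 13 N,N-diethyl-2-(2,4-dimethoxy-6-pentylphenoxy)-4-methoxy-6-methylbenzamide; 15 N-methoxy-N-methylhexanamide
Product: 18 N,N-diethyl-2-(2,4-dimethoxy-6-pentylphenoxy)-4-methoxy-6-(2-oxoheptyl)benzamide, via benzylic organolithium 16 (not isolated), via lithium hemiaminal alkoxide 17 (not isolated)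
Conditions: LiN(i-Pr)2 (1.3 equiv), THF, −78 °C; then 15 (1.5 equiv), −78→−40 °C; aq. NH4Cl
Reagents that add atoms: none
Why: Lateral (benzylic) lithiation of an ortho-toluamide, in which the amide carbonyl directs and stabilises the CH2Li, followed by Weinreb ketone synthesis; the chelated adduct 17 survives until work-up, so neither over-addition nor quenching of 16 by the more acidic ketone should occur.

Step 10
Reactants: 18 N,N-diethyl-2-(2,4-dimethoxy-6-pentylphenoxy)-4-methoxy-6-(2-oxoheptyl)benzamide
Product: 19 8-(2,4-dimethoxy-6-pentylphenoxy)-6-methoxy-3-pentyl-1H-isochromen-1-one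
Conditions: TsOH·H2O (0.2 equiv), AcOH, 110 °C
Reagents that add atoms: none
Why: Acid-catalysed enol lactonisation (intramolecular transacylation of a keto amide); the enol oxygen of the benzyl ketone attacks the protonated amide carbonyl in a six-membered closure and diethylamine leaves as its ammonium salt, giving the conjugated 3-alkylisocoumarin.

Step 11
Reactants: 19 8-(2,4-dimethoxy-6-pentylphenoxy)-6-methoxy-3-pentyl-1H-isochromen-1-one
Product: 20 8-(2,4-dihydroxy-6-pentylphenoxy)-6-hydroxy-3-pentyl-1H-isochromen-1-one (CNP0213708.0)
Conditions: BBr3 (8 equiv), CH2Cl2, −78 °C→rt; then ice-water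
Reagents that add atoms: none
Why: Lewis acid cleavage of aryl methyl ethers; BBr3 coordinates each methoxy oxygen and bromide removes the methyl group by SN2, whereas the diaryl ether (no sp3 carbon on oxygen) and the enol lactone should not be cleaved.

**Compound list**

1 | methyl orsellinate (methyl 2,4-dihydroxy-6-methylbenzoate) | COC(=O)c1c(C)cc(O)cc1O | starting material
2 | methyl 2-hydroxy-4-methoxy-6-methylbenzoate | COC(=O)c1c(C)cc(OC)cc1O | intermediate
3 | 2-hydroxy-4-methoxy-6-methylbenzoic acid | OC(=O)c1c(C)cc(OC)cc1O | intermediate
4 | 2-hydroxy-4-methoxy-6-methylbenzoyl chloride (not isolated) | ClC(=O)c1c(C)cc(OC)cc1O | intermediate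
5 | N,N-diethyl-2-hydroxy-4-methoxy-6-methylbenzamide | CCN(CC)C(=O)c1c(C)cc(OC)cc1O | intermediate
6 | methyl bromoacetate | COC(=O)CBr | starting material
7 | methyl 2-[2-(diethylcarbamoyl)-5-methoxy-3-methylphenoxy]acetate | COC(=O)COc1cc(OC)cc(C)c1C(=O)N(CC)CC | intermediate
8 | nonane-2,4-dione | CCCCCC(=O)CC(C)=O | starting material
9 | dilithium nona-1,3-diene-2,4-diolate, the 1,3-dianion of 8 (not isolated) | [Li+].[Li+].C=C([O-])C=C([O-])CCCCC | intermediate
10 | N,N-diethyl-4-methoxy-6-methyl-2-[(2,4,6-trioxoundecyl)oxy]benzamide (drawn as the triketo tautomer) | CCCCCC(=O)CC(=O)CC(=O)COc1cc(OC)cc(C)c1C(=O)N(CC)CC | intermediate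
11 | N,N-diethyl-2-[(6-hydroxy-2,4-dioxo-6-pentylcyclohexyl)oxy]-4-methoxy-6-methylbenzamide, mixture of stereoisomers (not isolated) | CCCCCC1(O)CC(=O)CC(=O)C1Oc1cc(OC)cc(C)c1C(=O)N(CC)CC | intermediate
12 | N,N-diethyl-2-(2,4-dihydroxy-6-pentylphenoxy)-4-methoxy-6-methylbenzamide | CCCCCc1cc(O)cc(O)c1Oc1cc(OC)cc(C)c1C(=O)N(CC)CC | intermediate
13 | N,N-diethyl-2-(2,4-dimethoxy-6-pentylphenoxy)-4-methoxy-6-methylbenzamide | CCCCCc1cc(OC)cc(OC)c1Oc1cc(OC)cc(C)c1C(=O)N(CC)CC | intermediate
14 | hexanoyl chloride | CCCCCC(Cl)=O | starting material
15 | N-methoxy-N-methylhexanamide | CCCCCC(=O)N(C)OC | intermediate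
16 | benzylic organolithium of 13, lithiated at the 6-CH3 group (not isolated) | [Li]Cc1cc(OC)cc(Oc2c(OC)cc(OC)cc2CCCCC)c1C(=O)N(CC)CC | intermediate
17 | lithium hemiaminal alkoxide from 16 and 15, racemic (not isolated) | CCCCCC(O[Li])(Cc1cc(OC)cc(Oc2c(OC)cc(OC)cc2CCCCC)c1C(=O)N(CC)CC)N(C)OC | intermediate
18 | N,N-diethyl-2-(2,4-dimethoxy-6-pentylphenoxy)-4-methoxy-6-(2-oxoheptyl)benzamide | CCCCCC(=O)Cc1cc(OC)cc(Oc2c(OC)cc(OC)cc2CCCCC)c1C(=O)N(CC)CC | intermediate
19 | 8-(2,4-dimethoxy-6-pentylphenoxy)-6-methoxy-3-pentyl-1H-isochromen-1-one | CCCCCc1cc2cc(OC)cc(Oc3c(OC)cc(OC)cc3CCCCC)c2c(=O)o1 | intermediate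
20 | 8-(2,4-dihydroxy-6-pentylphenoxy)-6-hydroxy-3-pentyl-1H-isochromen-1-one (CNP0213708.0) | CCCCCc1cc2cc(O)cc(Oc3c(O)cc(O)cc3CCCCC)c2c(=O)o1 | target

**Step count.** Total: 11 steps. Longest linear sequence: 10 steps (steps 1–7 and 9–11, from methyl orsellinate); step 8 is a one-step side branch.

**Steps most likely to fail**

Step 6. The ring closure may start from the other chain end (C7 onto C2), or hydroxide may fragment the triketone by retro-Claisen cleavage before it cyclises; air oxidation of the electron-rich bis-phenoxide is a further loss. In that case ring C would be taken ready-made. Commercial 1,3-dimethoxy-5-pentylbenzene (CCCCCc1cc(OC)cc(OC)c1) would be iodinated with N-iodosuccinimide in MeCN at the position para to one methoxy group and ortho to the pentyl chain, to give 2-iodo-1,5-dimethoxy-3-pentylbenzene F1. Phenol 5 would then be arylated with F1 in an Ullmann diaryl ether synthesis (CuI, picolinic acid, K3PO4, DMSO, 100 °C). This fallback sets out from 5 and returns to the route at 13, bypassing steps 4–7. Coupling of two ortho-substituted partners is expected to be slow, which is why it is held in reserve.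

Step 5. Proton transfer from the α-aryloxy ester to the dianion may replace acylation, part of the dianion may form at C5 instead of C1, or the triketone may cyclodehydrate to a pyranone during acidic work-up. The fallback replaces the Claisen acylation by an aldol addition and oxidation. Ester 7 would be reduced with i-Bu2AlH (1.1 equiv, CH2Cl2, −78 °C) to N,N-diethyl-4-methoxy-6-methyl-2-(2-oxoethoxy)benzamide F2. Dienolate 9 (generated as in step 5) would add through its terminal carbon to this aldehyde at −78 °C to give N,N-diethyl-2-[(2-hydroxy-4,6-dioxoundecyl)oxy]-4-methoxy-6-methylbenzamide F3. Oxidation of the secondary alcohol with Dess–Martin periodinane in CH2Cl2 would give the triketone. This fallback sets out from 7 and returns at 10.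

Step 9. The benzylic anion may deprotonate amide 15 at its α-CH2 instead of adding to it, or attack the amide carbonyl of a second molecule of 13 if the mixture warms. The fallback uses an aldehyde, which adds faster than it enolises. Organolithium 16, generated as in step 9, would be quenched at −78 °C with hexanal (CCCCCC=O) to give N,N-diethyl-2-(2,4-dimethoxy-6-pentylphenoxy)-6-(2-hydroxyheptyl)-4-methoxybenzamide F4. Oxidation of the alcohol with Dess–Martin periodinane in CH2Cl2 would give the ketone. This fallback sets out from 13 and returns at 18.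

Further compounds

F1 | step 6 | 2-iodo-1,5-dimethoxy-3-pentylbenzene | CCCCCc1cc(OC)cc(OC)c1I
F2 | step 5 | N,N-diethyl-4-methoxy-6-methyl-2-(2-oxoethoxy)benzamide | O=CCOc1cc(OC)cc(C)c1C(=O)N(CC)CC
F3 | step 5 | N,N-diethyl-2-[(2-hydroxy-4,6-dioxoundecyl)oxy]-4-methoxy-6-methylbenzamide (racemic) | CCCCCC(=O)CC(=O)CC(O)COc1cc(OC)cc(C)c1C(=O)N(CC)CC
F4 | step 9 | N,N-diethyl-2-(2,4-dimethoxy-6-pentylphenoxy)-6-(2-hydroxyheptyl)-4-methoxybenzamide (racemic) | CCCCCC(O)Cc1cc(OC)cc(Oc2c(OC)cc(OC)cc2CCCCC)c1C(=O)N(CC)CC
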